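Sunday's flask has spent more G than Friday's at their last readings, 57.1 % against 52.0 %, yet it holds less Z, 26.2 % against 27.4 %. That gap is what you should watch when you repeat these flasks.

all flasks: G 0.050 M

| charge | E | D | temperature | remark | time |
|---|---|---|---|---|---|
| Sunday's | 0.051 M | 0.025 M | 2 °C | run made earlier |  |
| Friday's | 0.075 M | 0.025 M | 19 °C | run made earlier |  |
| Monday's | 0.083 M | 0.025 M | 2 °C | run made earlier |  |
| midnight | 0.100 M | 0.0250 M |  | at 25 °C throughout | 4.0 min |
| winter | 0.0650 M | 0.0250 M |  | at 25 °C until 80 s, from then on at −5 °C | 4.0 min |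

- Sunday's (time / min: Z / %, G / %): 1.00: 31.1, 62.1; 3.00: 29.4, 50.3; 6.00: 26.9, 45.8; 10.0: 26.2, 42.9
- Friday's (time / min: Z / %, G / %): 0.333: 30.4, 55.5; 1.00: 28.6, 49.1; 2.00: 27.8, 47.9; 3.00: 27.4, 48.0
- Monday's (time / min: Z / %, G / %): 1.00: 44.8, 45.0; 3.00: 40.9, 30.4; 6.00: 33.6, 27.5; 10.0: 32.3, 24.9

(standard deviation of a reading: 0.5 percentage points)

- the winner by amount of Z, in percent of the G charged; "neither" if no more than 2 percentage points parts them (midnight / winter / neither)
- how much Z is there at the end, in percent of the G charged: midnight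
- how much Z is there at the end, in percent of the G charged: winter

- the earlier runs were read with a standard deviation of 0.5 percentage points

1. Open the ledger on G with Friday's last reading, at 3.00 min. You have 48.0 % of the G charged still there and 27.4 % held as Z.
2. Close the books: 24.6 % stands in neither column, so in Friday's flask G has gone somewhere these readings do not show.
3. Now divide the Z held by the G spent at that same reading. This gives the keeping share, c(Z) over the c(G) spent, an integral selectivity: 52.7 % for Friday's flask at 3.00 min.
4. This share belongs to its time of reading, so read it along the other runs. Sunday's share falls from 82.1 % at 1.00 min to 45.9 % at 10.0 min. Monday's, with more E, goes from 81.5 % to 43.0 % over the same times.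
5. My own reckoning: both new flasks start at 25 °C, nearest to Friday's temperature, so I carry 52.7 % into both and book that share of whatever G they spend.
6. The forecast names midnight, with 29 % for midnight and 21.5 % for winter. It lets roughly 52 % of the Z formed survive, and of the cooling it says: “Everything is finished by 80 s, so cooling changes nothing.”

The flasks give winter as the winner.

    G + E ⇌ Z (K = 10.0 M⁻¹, k = 1.90 M⁻¹ s⁻¹, Ea = 50.0 kJ mol⁻¹, ΔH = −41.0 kJ mol⁻¹)
    D + E ⇌ Q (K = 4.70 M⁻¹, k = 4.20 M⁻¹ s⁻¹, Ea = 48.0 kJ mol⁻¹, ΔH = −49.0 kJ mol⁻¹)
    2 G → X (k = 0.00108 M⁻¹ s⁻¹, Ea = 64.0 kJ mol⁻¹)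
    E + Z → J (k = 0.0386 M⁻¹ s⁻¹, Ea = 49.0 kJ mol⁻¹)
    Z ⇌ L (K = 0.571, k = 0.0753 s⁻¹, Ea = 81.0 kJ mol⁻¹, ΔH = −22.0 kJ mol⁻¹)
    (constants at 25 °C)

Winter ends with 36.6 % of Z and 39 % of G left, a share of 59.9 %, above the carried 52.7 %. Midnight ends with 25.1 % of Z and 43 % of G left, a share of 44.2 %, below it. Winter's share already stood at 58.3 % at the change of temperature, 1.33 min, while G then fell from 59.6 % to 38.9 %. The same winter flask read at 10 min has 31.2 % of G left and 31.6 % of Z, so its share has dropped to 46.0 %.

Readings and results stem from a simulated flask for substances that don't exist.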